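In the early seconds of these flasks the substrate opens slowly, and each open intermediate it gives is caught at once by whichever partner gets there first.

    substrate → open intermediate (k1 = 0.027 s⁻¹)
    first nucleophile + open intermediate → target (k2 = 0.91 M⁻¹ s⁻¹)
    second nucleophile + open intermediate → other capture product (k3 = 0.92 M⁻¹ s⁻¹)
    open intermediate → solvolysis product (k4 = 0.38 s⁻¹)
    open intermediate → side product (k5 = 0.054 s⁻¹)
    crystals ⇌ target, rate k6*(cs6 - [target]) while solid is left; crystals form when [target] > cs6 (cs6 = 24 mM, k6 = 0.21 s⁻¹)
    open intermediate + capture agent → trapped intermediate (k7 = 0.42 M⁻¹ s⁻¹)

| setting | alder | larch | elm |
|---|---|---|---|
| substrate | 0.67 M | 0.67 M | 0.67 M |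
| first nucleophile | 1.50 equiv | 1.50 equiv | 1.50 equiv |
| second nucleophile | 1.00 equiv | 1.00 equiv | 1.00 equiv |
| capture agent | 0.0670 M | 0.0670 M | 0.0670 M |
| time | 30 s | 75 s | 190 s |

1. which of these there is most of at the end, counted by the substrate in it, alder (substrate / other capture product / target / solvolysis product / side product)
2. which of these there is most of at the end, counted by the substrate in it, larch (substrate / other capture product / target / solvolysis product / side product)
3. which of these there is most of at the end, counted by the substrate in it, elm (substrate / other capture product / target / solvolysis product / side product)
4. the largest of these amounts at the end, in percent of the substrate charged, alder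
5. the largest of these amounts at the end, in percent of the substrate charged, larch
6. the largest of these amounts at the end, in percent of the substrate charged, elm

- amounts and yields of target count crystals too
- given per volume of solution although it is solid: crystals
- run time (alder): 30 s

I need two clocks. The first belongs to the substrate: τA is the reciprocal of its opening constant.

τA = 37.0 s

The second belongs to the open intermediate, which leaves by the first nucleophile at 0.915 s⁻¹, by the second at 0.616 s⁻¹, and by solvolysis, the side step and the capture agent together at 0.462 s⁻¹.

τI = reciprocal of the sum = 0.502 s

This τI, the reciprocal of the summed exit rates of the open intermediate at the concentrations present, is what I carry. Because τA is 73.7 times longer, the open intermediate is a short-lived species at a low steady level, and the opening is the rate-limiting step. So I count what is left, not what is made: each second the same fraction of substrate opens, with no integral needed.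

fraction left = exp(−t/τA): alder 44.5%, larch 13.2%, elm 0.592%

What has gone divides at once. The first nucleophile has the largest exit, and its share is φ = its exit rate × τI.

φ = 45.9%

target = φ × fraction gone: alder 25.5%, larch 39.8%, elm 45.6%

Crystals count as target, so they change nothing in this count. Substrate therefore leads in alder, and target leads in larch and elm. My target figures run slightly high, since φ uses the charged concentrations.

The forecast gives substrate at 44.5% for alder, target at 38.5% for larch and target at 43.9% for elm, lower than my target figures for larch and elm, on the ground that “the products split according to their competing rates”.

The flask gives substrate at 44.5% for alder, target at 38.4% for larch and target at 43.8% for elm.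

At the end of larch, with 74% of the first nucleophile's charge and 74% of the second's left, τI has grown to 0.627 s, still far shorter than τA, and the open intermediate stands at 0.227% beside 13.2% substrate. For the neighbour flask, larch with 4.00 equiv of second nucleophile, τI at the charge is 0.260 s, which puts φ at 23.8% and the target at 20.7%; that flask holds 20.5% target, and its other capture product stands at 55.1%.

The constants stand for no real mixture, and the outcome is calculated.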